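**Strategy.** The dihydropyran ring is cut at C4–C4a and O1–C2. C2 becomes allylic if its side chain is shortened to a vinyl group, so C4–C3–C2, the C2 methyl and that vinyl map onto 3-methylpenta-1,4-diene, and O1/C4a onto the OH and C–I of 2-iodo-4-methoxy-6-methylphenol. One Pd-catalysed relay (arylpalladation, chain walk to a π-allyl, enantioselective phenoxide attack) joins these two achiral pieces, closes the ring and sets the C2 stereocentre. The vinyl group then takes on the rest of the chain by hydroboration/B-alkyl Suzuki coupling with a (Z)-enoate (E)-vinyl iodide, and saponification ends the route.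

Key step: step 2

Numbering used: chromane O1, C2, C3, C4, C4a, C5–C8, C8a; side chain C1′ (on C2) to C8′ (bearing CO2H). The target is (2R), 3′E, 7′Z. The vinylchromane 5 has the same spatial arrangement but is named (2S), because vinyl outranks C3.

The ligand in step 2 is defined as the enantiomer that gives the (2S)-chromane. The sense of induction of this relay cannot be predicted with certainty and is to be established on the first run.

**Step 1**
Reactants: 1 4-methoxy-2-methylphenol
Product: 2 2-iodo-4-methoxy-6-methylphenol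
Conditions: I2 (1.05 equiv), NaHCO3 (1.5 equiv), THF/H2O 1:1, 0 °C → rt
Reagents that add atoms: iodine, II
Why: Electrophilic aromatic iodination through the phenolate, whose oxygen outweighs OMe as a director; its para position is blocked by OMe and one ortho position by the methyl group, so iodine should enter the single free ortho position.

**Step 2**
Reactants: 2 2-iodo-4-methoxy-6-methylphenol; 3 3-methylpenta-1,4-diene (5 equiv)
Product: 5 (2S)-2-ethenyl-6-methoxy-2,8-dimethyl-3,4-dihydro-2H-chromene, via Pd–H-bound dienylphenol 4 (not isolated)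
Conditions: Pd2(dba)3·CHCl3 (2.5 mol %), N,N′-(trans-cyclohexane-1,2-diyl)bis[2-(diphenylphosphanyl)benzamide] (7.5 mol %, whichever enantiomer leads to the (2S)-chromane), K2CO3 (2 equiv), 1,4-dioxane, 70 °C, sealed tube
Reagents that add atoms: none
Why: Proposed new method: Pd(0)L* inserts into the C–I bond of 2, the aryl group adds to the terminal CH2 of one vinyl group of 3 (this makes the C4–C4a bond), β-hydride elimination of the allylic C–H next to palladium gives the Pd–H-bound diene 4, and re-insertion with the opposite regiochemistry gives a 1-methyl-1-(2-arylethyl)-η3-allylpalladium species that the ortho-phenoxide attacks at its fully substituted terminus (this makes the O1–C2 bond) with release of Pd(0). The closest known reaction types are the ligand-free Pd-catalysed annulation of o-iodophenols with 1,4-dienes to 2-vinylchromanes and the asymmetric Pd-catalysed intramolecular allylic etherification of phenols to 2-methyl-2-vinylchromanes through the same kind of π-allyl intermediate; their merger into one enantioselective relay that creates a fully substituted C–O centre is the new element. The one ring closed, the dihydropyran ring, forms by 6-exo attack of oxygen on the allyl terminus (the vinyl group stays outside the ring), favoured over the 8-membered closure at the CH2 terminus. The C2 stereocentre is set in this C–O bond formation under control of the chiral diphosphine: the two faces of the allyl interconvert through the η1 form bound at the CH2 terminus, and the ligand pocket should let the phenoxide attack, anti to palladium, only one of them. The step needs migration of palladium toward the second vinyl group and not loss of a Heck diene, which the conjugated π-allyl sink secures (free 4 can re-enter by hydropalladation), and single arylation of 3, secured by its excess; the two vinyl groups of 3 are enantiotopic and the centre created by the insertion is erased in 4, so no regiochemical or diastereochemical choice is left open at that stage.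

**Step 3**
Reactants: 6 pent-4-yn-1-ol
Product: 9 (E)-5-iodo-4-methylpent-4-en-1-ol, via aluminium alkoxide 7 (not isolated), via vinylalane 8 (not isolated)
Conditions: AlMe3 (3 equiv), Cp2ZrCl2 (0.25 equiv), CH2Cl2, 0 °C → rt; then I2 (1.2 equiv), THF, −30 → 0 °C; aqueous work-up
Reagents that add atoms: trimethylaluminium, C[Al](C)C; iodine, II
Why: Zr-catalysed Negishi carboalumination adds Me and Al syn across the terminal alkyne with Al on the terminal carbon (the OH is first capped as its aluminium alkoxide), and iodinolysis of the C–Al bond with retention gives the (E)-vinyl iodide.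

**Step 4**
Reactants: 9 (E)-5-iodo-4-methylpent-4-en-1-ol
Product: 10 (E)-5-iodo-4-methylpent-4-enal
Conditions: Dess–Martin periodinane (1.2 equiv), CH2Cl2, 0 °C → rt
Reagents that add atoms: none
Why: Dess–Martin oxidation of a primary alcohol to the aldehyde under neutral, non-aqueous conditions that leave the vinyl iodide and its geometry untouched.

**Step 5**
Reactants: 10 (E)-5-iodo-4-methylpent-4-enal; 11 ethyl 2-[bis(2,2,2-trifluoroethoxy)phosphoryl]propanoate (1.2 equiv)
Product: 13 ethyl (2Z,6E)-7-iodo-2,6-dimethylhepta-2,6-dienoate, via potassium phosphonate carbanion 12 (not isolated)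
Conditions: KHMDS (1.15 equiv), 18-crown-6 (3 equiv), THF, −78 °C
Reagents that add atoms: none
Why: Still–Gennari variant of the Horner–Wadsworth–Emmons olefination: with the bis(trifluoroethyl) phosphonate and a dissociated potassium counter-ion, elimination from the kinetic adduct outruns its equilibration, which should give the (Z)-2-methyl-enoate.

**Step 6**
Reactants: 5 (2S)-2-ethenyl-6-methoxy-2,8-dimethyl-3,4-dihydro-2H-chromene; 13 ethyl (2Z,6E)-7-iodo-2,6-dimethylhepta-2,6-dienoate
Product: 15 ethyl (2Z,6E)-9-[(2R)-6-methoxy-2,8-dimethyl-3,4-dihydro-2H-chromen-2-yl]-2,6-dimethylnona-2,6-dienoate, via B-alkyl-9-BBN 14 (not isolated)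
Conditions: 5, 9-BBN (1.3 equiv), THF, 0 °C → rt; then 3 M aq. K3PO4 (3 equiv), 13, Pd(dppf)Cl2·CH2Cl2 (5 mol %), AsPh3 (10 mol %), DMF, rt
Reagents that add atoms: none
Why: 9-BBN hydroborates the monosubstituted vinyl group at its terminal carbon, and B-alkyl Suzuki–Miyaura coupling of the primary borane with the vinyl iodide proceeds with retention of the (E) geometry; the C2 stereocentre and the (Z)-enoate are not touched.

**Step 7**
Reactants: 15 ethyl (2Z,6E)-9-[(2R)-6-methoxy-2,8-dimethyl-3,4-dihydro-2H-chromen-2-yl]-2,6-dimethylnona-2,6-dienoate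
Product: 17 (2Z,6E)-9-[(2R)-6-methoxy-2,8-dimethyl-3,4-dihydro-2H-chromen-2-yl]-2,6-dimethylnona-2,6-dienoic acid, via lithium carboxylate 16 (not isolated)
Conditions: LiOH·H2O (5 equiv), THF/EtOH/H2O 3:1:1, rt; then 1 M HCl to pH 3
Reagents that add atoms: lithium hydroxide, [Li+].[OH-]
Why: Saponification of the ethyl ester (acyl–oxygen cleavage) at room temperature and acidification; mild hydroxide conditions are chosen so that the (Z)-2-methyl-enoate should not isomerise.

**Compound list**
1 | 4-methoxy-2-methylphenol | COc1ccc(O)c(C)c1 | starting material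
2 | 2-iodo-4-methoxy-6-methylphenol | COc1cc(C)c(O)c(I)c1 | intermediate
3 | 3-methylpenta-1,4-diene | C=CC(C)C=C | starting material
4 | 4-methoxy-2-methyl-6-[(2E)-3-methylpenta-2,4-dien-1-yl]phenol, held on Pd–H | COc1cc(C)c(O)c(C/C=C(\C)C=C)c1 | intermediate (not isolated)
5 | (2S)-2-ethenyl-6-methoxy-2,8-dimethyl-3,4-dihydro-2H-chromene | COc1cc(C)c2c(c1)CC[C@@](C)(C=C)O2 | intermediate
6 | pent-4-yn-1-ol | C#CCCCO | starting material
7 | dimethylaluminium pent-4-yn-1-olate | C#CCCCO[Al](C)C | intermediate (not isolated)
8 | (E)-vinylalane, dimethylaluminium (E)-5-(dimethylalumanyl)-4-methylpent-4-en-1-olate | C[Al](C)OCCC/C(C)=C/[Al](C)C | intermediate (not isolated)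
9 | (E)-5-iodo-4-methylpent-4-en-1-ol | OCCC/C(C)=C/I | intermediate
10 | (E)-5-iodo-4-methylpent-4-enal | O=CCC/C(C)=C/I | intermediate
11 | ethyl 2-[bis(2,2,2-trifluoroethoxy)phosphoryl]propanoate | CCOC(=O)C(C)P(=O)(OCC(F)(F)F)OCC(F)(F)F | starting material
12 | potassium carbanion of 11 | CCOC(=O)[C-](C)P(=O)(OCC(F)(F)F)OCC(F)(F)F.[K+] | intermediate (not isolated)
13 | ethyl (2Z,6E)-7-iodo-2,6-dimethylhepta-2,6-dienoate | I/C=C(\C)CC/C=C(/C)C(=O)OCC | intermediate
14 | 9-{2-[(2R)-6-methoxy-2,8-dimethyl-3,4-dihydro-2H-chromen-2-yl]ethyl}-9-borabicyclo[3.3.1]nonane | COc1cc(C)c2c(c1)CC[C@@](C)(CCB1C3CCCC1CCC3)O2 | intermediate (not isolated)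
15 | ethyl (2Z,6E)-9-[(2R)-6-methoxy-2,8-dimethyl-3,4-dihydro-2H-chromen-2-yl]-2,6-dimethylnona-2,6-dienoate | COc1cc(C)c2c(c1)CC[C@@](C)(CC/C=C(\C)CC/C=C(/C)C(=O)OCC)O2 | intermediate
16 | lithium (2Z,6E)-9-[(2R)-6-methoxy-2,8-dimethyl-3,4-dihydro-2H-chromen-2-yl]-2,6-dimethylnona-2,6-dienoate | COc1cc(C)c2c(c1)CC[C@@](C)(CC/C=C(\C)CC/C=C(/C)C(=O)[O-])O2.[Li+] | intermediate (not isolated)
17 | (2Z,6E)-9-[(2R)-6-methoxy-2,8-dimethyl-3,4-dihydro-2H-chromen-2-yl]-2,6-dimethylnona-2,6-dienoic acid | COc1cc(C)c2c(c1)CC[C@@](C)(CC/C=C(\C)CC/C=C(/C)C(=O)O)O2 | target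

**Total step count:** 7
**Longest linear sequence:** 5 steps (steps 3, 4, 5, 6, 7, from 6 to 17)

**Steps most likely to fail**

1. Step 2 (Proposed new method). The phenoxide may attack both allyl faces if face exchange through the η1 form is slower than ring closure. Pd–H may also leave the diene before re-insertion, so that the reaction stops at the open Heck product, and Pd(0) may re-ionise the tertiary allylic ether of the product and erode its enantiomeric purity. Fallback with known chemistry, from 2 to 5: 2 and 3 are annulated without a chiral ligand (Pd(OAc)2, n-Bu4NCl, Na2CO3, DMF, 80–100 °C), the known racemic version of the same two-bond ring formation, to give racemic 2-ethenyl-6-methoxy-2,8-dimethyl-3,4-dihydro-2H-chromene F1. The enantiomers are then separated by preparative chromatography on a polysaccharide chiral stationary phase; the (2S)-enantiomer is 5, and (2R)-2-ethenyl-6-methoxy-2,8-dimethyl-3,4-dihydro-2H-chromene F2 is set aside.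

2. Step 6. β-Hydride elimination or protodeboronation of the alkyl group may outrun transmetalation, and residual 9-BBN may reduce the enoate of 13. Fallback, from 5 to 15, with a Negishi coupling in place of the Suzuki coupling: hydroboration/oxidation of 5 (9-BBN; then NaOH, H2O2) should give 2-[(2S)-6-methoxy-2,8-dimethyl-3,4-dihydro-2H-chromen-2-yl]ethanol F3. I2, PPh3 and imidazole convert it into (2S)-2-(2-iodoethyl)-6-methoxy-2,8-dimethyl-3,4-dihydro-2H-chromene F4. Zinc insertion (Zn dust, LiCl, THF) gives {2-[(2S)-6-methoxy-2,8-dimethyl-3,4-dihydro-2H-chromen-2-yl]ethyl}zinc iodide F5, which is coupled with 13 (Pd(dppf)Cl2, THF, rt to 40 °C) to give 15.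

3. Step 7. The hindered (Z)-2-methyl-enoate may hydrolyse slowly, and prolonged exposure to hydroxide may isomerise it to the (E)-acid. Fallback, from 15 to 17, by reduction and re-oxidation in place of hydrolysis: DIBAL-H (CH2Cl2, −78 °C) should give (2Z,6E)-9-[(2R)-6-methoxy-2,8-dimethyl-3,4-dihydro-2H-chromen-2-yl]-2,6-dimethylnona-2,6-dien-1-ol F6. MnO2 (CH2Cl2, rt) oxidises it to (2Z,6E)-9-[(2R)-6-methoxy-2,8-dimethyl-3,4-dihydro-2H-chromen-2-yl]-2,6-dimethylnona-2,6-dienal F7, and Pinnick oxidation (NaClO2, NaH2PO4, 2-methylbut-2-ene, t-BuOH/H2O) gives 17.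

**Further compounds**
F1 | step 2 | racemic 2-ethenyl-6-methoxy-2,8-dimethyl-3,4-dihydro-2H-chromene | COc1cc(C)c2c(c1)CCC(C)(C=C)O2
F2 | step 2 | (2R)-2-ethenyl-6-methoxy-2,8-dimethyl-3,4-dihydro-2H-chromene | COc1cc(C)c2c(c1)CC[C@](C)(C=C)O2
F3 | step 6 | 2-[(2S)-6-methoxy-2,8-dimethyl-3,4-dihydro-2H-chromen-2-yl]ethanol | COc1cc(C)c2c(c1)CC[C@@](C)(CCO)O2
F4 | step 6 | (2S)-2-(2-iodoethyl)-6-methoxy-2,8-dimethyl-3,4-dihydro-2H-chromene | COc1cc(C)c2c(c1)CC[C@@](C)(CCI)O2
F5 | step 6 | {2-[(2S)-6-methoxy-2,8-dimethyl-3,4-dihydro-2H-chromen-2-yl]ethyl}zinc iodide | COc1cc(C)c2c(c1)CC[C@@](C)(CC[Zn]I)O2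
F6 | step 7 | (2Z,6E)-9-[(2R)-6-methoxy-2,8-dimethyl-3,4-dihydro-2H-chromen-2-yl]-2,6-dimethylnona-2,6-dien-1-ol | COc1cc(C)c2c(c1)CC[C@@](C)(CC/C=C(\C)CC/C=C(/C)CO)O2
F7 | step 7 | (2Z,6E)-9-[(2R)-6-methoxy-2,8-dimethyl-3,4-dihydro-2H-chromen-2-yl]-2,6-dimethylnona-2,6-dienal | COc1cc(C)c2c(c1)CC[C@@](C)(CC/C=C(\C)CC/C=C(/C)C=O)O2
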